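Retrosynthesis: remove the five silicon groups, then cut O5–C6 of ring C (ester carbonyl oxygen + alkyne), then O1–C7a and C3a–C4 of ring B in one operation (hydroxyl + alkyne + CO), then C2–C3 (aryl aldehyde + allenylstannane), then C3–C3a (ring D aldehyde + aryl diyne).
Enabling feature (furo[3,2-c]pyran-4-one numbering; ring A = catechol on C2, ring B = dihydrofuran, ring C = fused pyranone, ring D = pendant pyranone on C3): the fusion carbons C3a and C7a shared by rings B and C, followed by C7 and C6 of ring C, are at the oxidation level of a conjugated diyne. The C2 oxygen can reach C7a, C4 is a single carbon at the acid level and can enter as CO, and O5 can be the carbonyl oxygen of the ester so formed.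
Forward order: both catechol units come from 3,4-dihydroxybenzaldehyde and ring D from 4-hydroxy-6-methyl-2H-pyran-2-one. The chain is joined at C3–C3a, then at C2–C3; ring B closes, then ring C, and all silicon groups leave together at the end.
Stereochemistry: the target is the cis-(2R,3S) isomer. A Zn–ProPhenol alkynylation sets a carbinol centre at the future C3, and anti SN2' stannylation turns it into an allene axis. Anti SE2' addition converts the axis into C3 (S), its open transition state sets C2 (R) syn, and syn becomes cis unchanged.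

Key step: step 11

Assumption: (R,R)-ProPhenol is taken to deliver the diynyl group to the Re face of the ring D aldehyde, as with aryl and α,β-unsaturated aldehydes. The configuration of the propargylic alcohol is to be checked through its MTPA esters, and the equally available (S,S)-ligand is used if the sense is reversed.
Abbreviations: TBS = tert-butyldimethylsilyl; TMSE = 2-(trimethylsilyl)ethyl.

Step 1
Reactants: 1 3,4-dihydroxybenzaldehyde
Product: 2 3,4-bis(tert-butyldimethylsilyloxy)benzaldehyde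
Conditions: TBSCl (2.4 equiv), imidazole, DMF, rt
Reagents that add atoms: tert-butyldimethylsilyl chloride, CC(C)(C)[Si](C)(C)Cl
Why: Imidazole-promoted silylation of phenols is routine, and the bis-silyl ether shields the catechol from oxidation and metal chelation until the fluoride step at the end.

Step 2
Reactants: 2 3,4-bis(tert-butyldimethylsilyloxy)benzaldehyde
Product: 3 4-(2,2-dibromoethenyl)-1,2-bis(tert-butyldimethylsilyloxy)benzene
Conditions: CBr4, PPh3, CH2Cl2, 0 °C
Reagents that add atoms: carbon tetrabromide, BrC(Br)(Br)Br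
Why: Ramirez dibromo-olefination (first stage of the Corey–Fuchs sequence) works well on electron-rich benzaldehydes, and its neutral medium leaves aryl silyl ethers untouched.

Step 3
Reactants: 3 4-(2,2-dibromoethenyl)-1,2-bis(tert-butyldimethylsilyloxy)benzene; 4 trimethylsilylacetylene
Product: 5 {4-[3,4-bis(tert-butyldimethylsilyloxy)phenyl]buta-1,3-diyn-1-yl}trimethylsilane
Conditions: Pd2(dba)3 (2.5 mol %), P(4-MeOC6H4)3 (10 mol %), Et3N, DMF, 80 °C, sealed tube
Reagents that add atoms: none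
Why: Sonogashira-type coupling of a 1,1-dibromoalkene with a terminal alkyne under an electron-rich phosphine also loses the second HBr, so the unsymmetrical 1,3-diyne forms directly and without the homocoupling typical of copper-mediated diyne syntheses.

Step 4
Reactants: 5 {4-[3,4-bis(tert-butyldimethylsilyloxy)phenyl]buta-1,3-diyn-1-yl}trimethylsilane
Product: 6 4-(buta-1,3-diyn-1-yl)-1,2-bis(tert-butyldimethylsilyloxy)benzene
Conditions: AgNO3 (10 mol %), acetone/H2O, rt, dark; extracted into toluene, dried, used at once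
Reagents that add atoms: none
Why: Silver-catalysed protiodesilylation cleaves the C(sp)–Si bond through a silver acetylide under neutral conditions that spare the base-sensitive aryl silyl ethers, and the fragile terminal diyne is never concentrated to dryness.

Step 5
Reactants: 7 4-hydroxy-6-methyl-2H-pyran-2-one
Product: 8 6-methyl-4-[2-(trimethylsilyl)ethoxy]-2H-pyran-2-one
Conditions: 2-(trimethylsilyl)ethanol, PPh3, DIAD, THF, 0 °C to rt
Reagents that add atoms: 2-(trimethylsilyl)ethanol, C[Si](C)(C)CCO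
Why: Mitsunobu alkylation of this acidic vinylogous acid takes place at O4 to give the 4-alkoxy-2-pyranone, and the TMSE group then behaves as a vinylogous ester that fluoride removes together with the silyl ethers.

Step 6
Reactants: 8 6-methyl-4-[2-(trimethylsilyl)ethoxy]-2H-pyran-2-one
Product: 9 2-oxo-4-[2-(trimethylsilyl)ethoxy]-2H-pyran-6-carbaldehyde
Conditions: SeO2, 1,4-dioxane, 150 °C, sealed tube
Reagents that add atoms: selenium dioxide, O=[Se]=O
Why: Riley oxidation converts the activated C6 methyl group of 4-alkoxy-6-methyl-2-pyranones into the aldehyde, and the ring positions and the TMSE ether are expected to be inert to the reagent.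

Step 7
Reactants: 6 4-(buta-1,3-diyn-1-yl)-1,2-bis(tert-butyldimethylsilyloxy)benzene; 9 2-oxo-4-[2-(trimethylsilyl)ethoxy]-2H-pyran-6-carbaldehyde
Product: 11 6-{(1R)-5-[3,4-bis(TBSO)phenyl]-1-hydroxypenta-2,4-diyn-1-yl}-4-[2-(trimethylsilyl)ethoxy]-2H-pyran-2-one, via methylzinc diynide 10 (not isolated)
Conditions: 6 (1.5 equiv), Me2Zn, (R,R)-ProPhenol (10 mol %), Ph3PO (20 mol %), toluene, 0 °C; then 9, 4 °C; aqueous work-up
Reagents that add atoms: none
Why: In the Zn–ProPhenol catalysed asymmetric addition of a terminal 1,3-diyne to an aldehyde, the dinuclear zinc complex holds aldehyde and alkynyl group on neighbouring zinc atoms and delivers the diynyl group to the Re face of 9, which sets the (R) carbinol centre.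

Step 8
Reactants: 11 6-{(1R)-5-[3,4-bis(TBSO)phenyl]-1-hydroxypenta-2,4-diyn-1-yl}-4-[2-(trimethylsilyl)ethoxy]-2H-pyran-2-one
Product: 12 (1R)-5-[3,4-bis(TBSO)phenyl]-1-{2-oxo-4-[2-(trimethylsilyl)ethoxy]-2H-pyran-6-yl}penta-2,4-diyn-1-yl methanesulfonate
Conditions: MsCl, Et3N, CH2Cl2, −78 °C; used without chromatography
Reagents that add atoms: methanesulfonyl chloride, CS(=O)(=O)Cl
Why: Sulfonylation at low temperature leaves the C–O bond intact, so the (R) configuration is kept, and the electron-poor pyranone suppresses ionisation of the mesylate.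

Step 9
Reactants: 12 (1R)-5-[3,4-bis(TBSO)phenyl]-1-{2-oxo-4-[2-(trimethylsilyl)ethoxy]-2H-pyran-6-yl}penta-2,4-diyn-1-yl methanesulfonate
Product: 13 (aR)-6-{5-[3,4-bis(TBSO)phenyl]-3-(tributylstannyl)penta-1,2-dien-4-yn-1-yl}-4-[2-(trimethylsilyl)ethoxy]-2H-pyran-2-one
Conditions: Bu3SnH, LiN(iPr)2, THF, −78 to 0 °C; CuBr·SMe2, −78 °C; then 12, −78 °C
Reagents that add atoms: tributyltin hydride, CCCC[SnH](CCCC)CCCC
Why: Stannylcuprate displacement of a propargylic mesylate is an anti SN2' process at the distal carbon of the nearer triple bond, so the (R) centre becomes the (aR) axis of the allenylstannane and the outer alkyne stays as the alkynyl substituent.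

Step 10
Reactants: 13 (aR)-6-{5-[3,4-bis(TBSO)phenyl]-3-(tributylstannyl)penta-1,2-dien-4-yn-1-yl}-4-[2-(trimethylsilyl)ethoxy]-2H-pyran-2-one; 2 3,4-bis(tert-butyldimethylsilyloxy)benzaldehyde
Product: 14 6-{(1R,2S)-1,6-bis[3,4-bis(TBSO)phenyl]-1-hydroxyhexa-3,5-diyn-2-yl}-4-[2-(trimethylsilyl)ethoxy]-2H-pyran-2-one (syn)
Conditions: 2 (1.2 equiv), BF3·OEt2 (2.2 equiv), CH2Cl2, −78 °C; aq NaHCO3 at −78 °C
Reagents that add atoms: none
Why: In this Lewis-acid-promoted SE2' addition of an allenylstannane the complexed aldehyde approaches the allene anti to the C–Sn bond, which turns the (aR) axis into the (S) centre, and the open transition state that keeps the aryl group away from ring D exposes the Re face of 2 and should give the syn (1R) carbinol.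

Step 11
Reactants: 14 6-{(1R,2S)-1,6-bis[3,4-bis(TBSO)phenyl]-1-hydroxyhexa-3,5-diyn-2-yl}-4-[2-(trimethylsilyl)ethoxy]-2H-pyran-2-one
Product: 15 methyl (4S,5R)-5-[3,4-bis(TBSO)phenyl]-2-{[3,4-bis(TBSO)phenyl]ethynyl}-4-{2-oxo-4-[2-(trimethylsilyl)ethoxy]-2H-pyran-6-yl}-4,5-dihydrofuran-3-carboxylate (cis)
Conditions: PdI2 (5 mol %), KI (50 mol %), CO/air 4:1 (40 bar), MeOH/1,4-dioxane 1:1, 60 °C, autoclave
Reagents that add atoms: carbon monoxide, [C-]#[O+]; methanol, CO
Why: Proposed new method: [PdI4]2− formed from PdI2 and KI binds the C3a≡C7a triple bond of 14, the C2 hydroxyl adds anti to C7a, the alkenyl–palladium bond left at C3a inserts CO, methanolysis of the acylpalladium iodide releases ester 15 with HI and zerovalent palladium, and O2 oxidises HI to I2, which regenerates PdI2. The closest known reaction type is the PdI2/KI oxidative heterocyclisation–alkoxycarbonylation of 3-yn-1-ols and 3-yne-1,2-diols that carry an isolated alkyne, and attack of a tethered heteroatom on the inner carbon of a 1,3-diyne is known from 2-(buta-1,3-diynyl)phenols and -anilines; the two have not been combined on a conjugated diynyl carbinol. Ring B closes in the 5-endo-dig mode. No stereocentre is made: the C2–O and C3–H bonds stay intact, so the syn relation of 14 appears as the cis relation of 15. The step needs oxygen attack at C7a alone and CO insertion ahead of protonolysis; attack at C3a would give an oxetane and attack at C7 or C6 a small ring holding a triple bond, so geometry leaves only C7a, while the CO pressure drives insertion. The base-free medium, the low stationary concentration of HI and the moderate temperature protect the acidic C3–H, the benzylic C2–O bond, the silyl ethers and the outer alkyne, which as an internal alkyne without a tethered nucleophile is not expected to be carbonylated by this catalyst.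

Step 12
Reactants: 15 methyl (4S,5R)-5-[3,4-bis(TBSO)phenyl]-2-{[3,4-bis(TBSO)phenyl]ethynyl}-4-{2-oxo-4-[2-(trimethylsilyl)ethoxy]-2H-pyran-6-yl}-4,5-dihydrofuran-3-carboxylate
Product: 16 (2R,3S)-2,6-bis[3,4-bis(TBSO)phenyl]-3-{2-oxo-4-[2-(trimethylsilyl)ethoxy]-2H-pyran-6-yl}-2,3-dihydro-4H-furo[3,2-c]pyran-4-one
Conditions: Ph3PAuNTf2 (5 mol %), H2O (2 equiv), ClCH2CH2Cl, 40 °C
Reagents that add atoms: none
Why: Cationic gold activates the remaining alkyne of this (Z)-2-en-4-ynoate, the electron-rich ester carbonyl oxygen attacks the aryl-bearing carbon C6 in the 6-endo-dig mode favoured by the donor aryl group and by formation of the aromatic pyranone, and water takes up the methyl group of the 2-methoxypyrylium as methanol and supplies the proton for protodeauration, a cyclisation well known for alkyl 2-alkynylbenzoates and enynoates.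

Step 13
Reactants: 16 (2R,3S)-2,6-bis[3,4-bis(TBSO)phenyl]-3-{2-oxo-4-[2-(trimethylsilyl)ethoxy]-2H-pyran-6-yl}-2,3-dihydro-4H-furo[3,2-c]pyran-4-one
Product: 17 (2R,3S)-2,6-bis(3,4-dihydroxyphenyl)-3-(4-hydroxy-2-oxo-2H-pyran-6-yl)-2,3-dihydro-4H-furo[3,2-c]pyran-4-one (CNP0224684.1)
Conditions: TBAF/AcOH 1:1 (8 equiv), THF, 0 °C to rt, argon
Reagents that add atoms: none
Why: Fluoride cleaves the four aryl silyl ethers and fragments the TMSE vinylogous ester to ethene, while one equivalent of acetic acid per fluoride protonates each phenoxide at once, so C3–H should not be removed, ring B should not open through a para-quinone methide, and neither stereocentre is touched.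

Compound list
1 | 3,4-dihydroxybenzaldehyde | O=Cc1ccc(O)c(O)c1 | starting material
2 | 3,4-bis(tert-butyldimethylsilyloxy)benzaldehyde | O=Cc1ccc(O[Si](C)(C)C(C)(C)C)c(O[Si](C)(C)C(C)(C)C)c1 | intermediate
3 | 4-(2,2-dibromoethenyl)-1,2-bis(tert-butyldimethylsilyloxy)benzene | BrC(Br)=Cc1ccc(O[Si](C)(C)C(C)(C)C)c(O[Si](C)(C)C(C)(C)C)c1 | intermediate
4 | trimethylsilylacetylene | C#C[Si](C)(C)C | starting material
5 | {4-[3,4-bis(tert-butyldimethylsilyloxy)phenyl]buta-1,3-diyn-1-yl}trimethylsilane | C[Si](C)(C)C#CC#Cc1ccc(O[Si](C)(C)C(C)(C)C)c(O[Si](C)(C)C(C)(C)C)c1 | intermediate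
6 | 4-(buta-1,3-diyn-1-yl)-1,2-bis(tert-butyldimethylsilyloxy)benzene | C#CC#Cc1ccc(O[Si](C)(C)C(C)(C)C)c(O[Si](C)(C)C(C)(C)C)c1 | intermediate
7 | 4-hydroxy-6-methyl-2H-pyran-2-one | Cc1cc(O)cc(=O)o1 | starting material
8 | 6-methyl-4-[2-(trimethylsilyl)ethoxy]-2H-pyran-2-one | Cc1cc(OCC[Si](C)(C)C)cc(=O)o1 | intermediate
9 | 2-oxo-4-[2-(trimethylsilyl)ethoxy]-2H-pyran-6-carbaldehyde | O=Cc1cc(OCC[Si](C)(C)C)cc(=O)o1 | intermediate
10 | methyl{4-[3,4-bis(TBSO)phenyl]buta-1,3-diyn-1-yl}zinc (not isolated) | C[Zn]C#CC#Cc1ccc(O[Si](C)(C)C(C)(C)C)c(O[Si](C)(C)C(C)(C)C)c1 | intermediate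
11 | 6-{(1R)-5-[3,4-bis(TBSO)phenyl]-1-hydroxypenta-2,4-diyn-1-yl}-4-[2-(trimethylsilyl)ethoxy]-2H-pyran-2-one | O[C@@H](c1cc(OCC[Si](C)(C)C)cc(=O)o1)C#CC#Cc1ccc(O[Si](C)(C)C(C)(C)C)c(O[Si](C)(C)C(C)(C)C)c1 | intermediate
12 | (1R)-5-[3,4-bis(TBSO)phenyl]-1-{2-oxo-4-[2-(trimethylsilyl)ethoxy]-2H-pyran-6-yl}penta-2,4-diyn-1-yl methanesulfonate | CS(=O)(=O)O[C@@H](c1cc(OCC[Si](C)(C)C)cc(=O)o1)C#CC#Cc1ccc(O[Si](C)(C)C(C)(C)C)c(O[Si](C)(C)C(C)(C)C)c1 | intermediate
13 | (aR)-6-{5-[3,4-bis(TBSO)phenyl]-3-(tributylstannyl)penta-1,2-dien-4-yn-1-yl}-4-[2-(trimethylsilyl)ethoxy]-2H-pyran-2-one | [H]C(c1cc(OCC[Si](C)(C)C)cc(=O)o1)=[C@]=C([Sn](CCCC)(CCCC)CCCC)C#Cc1ccc(O[Si](C)(C)C(C)(C)C)c(O[Si](C)(C)C(C)(C)C)c1 | intermediate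
14 | 6-{(1R,2S)-1,6-bis[3,4-bis(TBSO)phenyl]-1-hydroxyhexa-3,5-diyn-2-yl}-4-[2-(trimethylsilyl)ethoxy]-2H-pyran-2-one | O[C@@H](c1ccc(O[Si](C)(C)C(C)(C)C)c(O[Si](C)(C)C(C)(C)C)c1)[C@@H](c1cc(OCC[Si](C)(C)C)cc(=O)o1)C#CC#Cc1ccc(O[Si](C)(C)C(C)(C)C)c(O[Si](C)(C)C(C)(C)C)c1 | intermediate
15 | methyl (4S,5R)-5-[3,4-bis(TBSO)phenyl]-2-{[3,4-bis(TBSO)phenyl]ethynyl}-4-{2-oxo-4-[2-(trimethylsilyl)ethoxy]-2H-pyran-6-yl}-4,5-dihydrofuran-3-carboxylate | COC(=O)C1=C(C#Cc2ccc(O[Si](C)(C)C(C)(C)C)c(O[Si](C)(C)C(C)(C)C)c2)O[C@@H](c2ccc(O[Si](C)(C)C(C)(C)C)c(O[Si](C)(C)C(C)(C)C)c2)[C@H]1c1cc(OCC[Si](C)(C)C)cc(=O)o1 | intermediate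
16 | (2R,3S)-2,6-bis[3,4-bis(TBSO)phenyl]-3-{2-oxo-4-[2-(trimethylsilyl)ethoxy]-2H-pyran-6-yl}-2,3-dihydro-4H-furo[3,2-c]pyran-4-one | O=c1cc(OCC[Si](C)(C)C)cc([C@H]2c3c(cc(-c4ccc(O[Si](C)(C)C(C)(C)C)c(O[Si](C)(C)C(C)(C)C)c4)oc3=O)O[C@H]2c2ccc(O[Si](C)(C)C(C)(C)C)c(O[Si](C)(C)C(C)(C)C)c2)o1 | intermediate
17 | (2R,3S)-2,6-bis(3,4-dihydroxyphenyl)-3-(4-hydroxy-2-oxo-2H-pyran-6-yl)-2,3-dihydro-4H-furo[3,2-c]pyran-4-one | O=c1cc(O)cc([C@H]2c3c(cc(-c4ccc(O)c(O)c4)oc3=O)O[C@H]2c2ccc(O)c(O)c2)o1 | target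

Total step count: 13. Longest linear sequence: 11 steps (1, 2, 3, 4, 7, 8, 9, 10, 11, 12, 13).

Steps most likely to fail

1. Step 11.
- What may go wrong: the alkenyl–palladium bond may be protonated before it takes up CO. Palladium may also engage the outer alkyne of the product, the benzylic alcohol may solvolyse in methanol, or the dihydrofuran may be dehydrogenated to the furan.
- Fallback (known chemistry), from 14 back to 15: the two bonds are made one after the other. 5-endo-dig iodocyclisation of the homopropargylic alcohol (I2, NaHCO3, MeCN, 0 °C) forms O1–C7a and gives the 4-iodo-2,3-dihydrofuran F1. Palladium-catalysed methoxycarbonylation of this alkenyl iodide (PdCl2(PPh3)2, CO 1 bar, MeOH/THF, iPr2NEt, 40 °C) then forms C3a–C4 and gives 15.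

2. Step 10.
- What may go wrong: facial selectivity on the aromatic aldehyde may be poor. Binding of BF3 to ring D may slow the already electron-poor allene, and the electron-rich benzylic boron alkoxide may ionise.
- Fallback, from 6 and 9 back to 14: an anti-selective closed transition state is combined with inversion of the carbinol. The alkynylation of step 7 run with (S,S)-ProPhenol gives the (S)-propargylic alcohol F2, and MsCl/Et3N gives the (S)-mesylate F3. PdCl2(dppf) (5 mol %) and InI in THF/HMPA convert F3 by anti oxidative addition and transmetalation with retention into the (aS)-allenylindium iodide methanesulfonate F4.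
- F4 adds to 2 through a cyclic transition state on the indium-bearing face to give the anti (1S,2S)-carbinol F5, which already has the correct centre next to ring D. Mitsunobu inversion with chloroacetic acid (PPh3, DIAD, toluene, 0 °C) gives the (1R,2S)-chloroacetate F6. Thiourea with NaHCO3 in EtOH/THF removes the chloroacetyl group and gives 14.

3. Step 13.
- What may go wrong: fluoride frees the para-phenoxide of ring A at a stage where O1 already belongs to a 4-hydroxy-2-pyranone, a good leaving group. Opening of ring B to a para-quinone methide and re-closure would erode the cis relation. Deprotonation at C3 and air oxidation of the catechols are further losses.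
- Fallback, from 15 to 17: the order of the last two operations is reversed. The buffered fluoride treatment (TBAF/AcOH, THF, 0 °C) is applied to 15, where O1 is only the enol ether oxygen of a β-alkoxyacrylate and leaves far less readily, and gives the fully desilylated methyl ester F7. The gold-catalysed 6-endo-dig lactonisation (Ph3PAuNTf2, H2O, MeCN/THF, rt) then closes ring C as the final step, without base or fluoride, and gives 17.

Further compounds
F1 | step 11 | 6-{(2R,3S)-2-[3,4-bis(TBSO)phenyl]-5-{[3,4-bis(TBSO)phenyl]ethynyl}-4-iodo-2,3-dihydrofuran-3-yl}-4-[2-(trimethylsilyl)ethoxy]-2H-pyran-2-one | IC1=C(C#Cc2ccc(O[Si](C)(C)C(C)(C)C)c(O[Si](C)(C)C(C)(C)C)c2)O[C@@H](c2ccc(O[Si](C)(C)C(C)(C)C)c(O[Si](C)(C)C(C)(C)C)c2)[C@H]1c1cc(OCC[Si](C)(C)C)cc(=O)o1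
F2 | step 10 | 6-{(1S)-5-[3,4-bis(TBSO)phenyl]-1-hydroxypenta-2,4-diyn-1-yl}-4-[2-(trimethylsilyl)ethoxy]-2H-pyran-2-one | O[C@H](c1cc(OCC[Si](C)(C)C)cc(=O)o1)C#CC#Cc1ccc(O[Si](C)(C)C(C)(C)C)c(O[Si](C)(C)C(C)(C)C)c1
F3 | step 10 | (1S)-5-[3,4-bis(TBSO)phenyl]-1-{2-oxo-4-[2-(trimethylsilyl)ethoxy]-2H-pyran-6-yl}penta-2,4-diyn-1-yl methanesulfonate | CS(=O)(=O)O[C@H](c1cc(OCC[Si](C)(C)C)cc(=O)o1)C#CC#Cc1ccc(O[Si](C)(C)C(C)(C)C)c(O[Si](C)(C)C(C)(C)C)c1
F4 | step 10 | (aS)-{1-[3,4-bis(TBSO)phenyl]-5-{2-oxo-4-[2-(trimethylsilyl)ethoxy]-2H-pyran-6-yl}penta-3,4-dien-1-yn-3-yl}indium iodide methanesulfonate | [H]C(c1cc(OCC[Si](C)(C)C)cc(=O)o1)=[C@@]=C([In](I)OS(C)(=O)=O)C#Cc1ccc(O[Si](C)(C)C(C)(C)C)c(O[Si](C)(C)C(C)(C)C)c1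
F5 | step 10 | 6-{(1S,2S)-1,6-bis[3,4-bis(TBSO)phenyl]-1-hydroxyhexa-3,5-diyn-2-yl}-4-[2-(trimethylsilyl)ethoxy]-2H-pyran-2-one | O[C@H](c1ccc(O[Si](C)(C)C(C)(C)C)c(O[Si](C)(C)C(C)(C)C)c1)[C@@H](c1cc(OCC[Si](C)(C)C)cc(=O)o1)C#CC#Cc1ccc(O[Si](C)(C)C(C)(C)C)c(O[Si](C)(C)C(C)(C)C)c1
F6 | step 10 | (1R,2S)-1,6-bis[3,4-bis(TBSO)phenyl]-2-{2-oxo-4-[2-(trimethylsilyl)ethoxy]-2H-pyran-6-yl}hexa-3,5-diyn-1-yl chloroacetate | O=C(CCl)O[C@@H](c1ccc(O[Si](C)(C)C(C)(C)C)c(O[Si](C)(C)C(C)(C)C)c1)[C@@H](c1cc(OCC[Si](C)(C)C)cc(=O)o1)C#CC#Cc1ccc(O[Si](C)(C)C(C)(C)C)c(O[Si](C)(C)C(C)(C)C)c1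
F7 | step 13 | methyl (4S,5R)-5-(3,4-dihydroxyphenyl)-2-[(3,4-dihydroxyphenyl)ethynyl]-4-(4-hydroxy-2-oxo-2H-pyran-6-yl)-4,5-dihydrofuran-3-carboxylate | COC(=O)C1=C(C#Cc2ccc(O)c(O)c2)O[C@@H](c2ccc(O)c(O)c2)[C@H]1c1cc(O)cc(=O)o1
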